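**Plan** (germacrane numbering: C8 = lactone O–CH, C7 = ring-fusion CH, C11=C13 = exocyclic methylene, C12 = lactone C=O; C10=C1 carries C14H2OH, C4=C5 carries C15H2O-acyl)
- Cuts, in retrosynthetic order: side-chain O–Si; C7–C8 together with O8–C12 (carbocycle and lactone at once); C13–Br and C7–C11 of a 2-(bromomethyl)enoate; the O15 acyl bond; C4=C5 and C3–C4; C10=C1.
- Forward: the C8–C9–C10(C14) end is built first as a 4-alkylidene-2-methoxytetrahydrofuran, a temporary ring that masks the C8 aldehyde and O14 together. The chain is then grown through C4=C5, acylated at O15 and finished as the 2-(bromomethyl)enoate. The lactol is closed to the ten-membered ring and the γ-lactone in one operation, and desilylation ends the route.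
- Stereochemistry: C10=C1 (C9 cis to C2) from an E-selective stabilised Wittig reaction; C4=C5 (C3 trans to C6) from a Z-selective Still–Gennari olefination; the side-chain (S) centre from methyl (S)-3-hydroxy-2-methylpropanoate; C7 (R) and C8 (S) both in the ring closure, relative by the chair transition state, absolute by a chiral ligand on chromium.
- Enabling feature: the α-methylene-γ-lactone O8–C12(=O)–C11(=C13)–C7 is the signature of a 2-(alkoxycarbonyl)allyl metal adding to an aldehyde. In the seco form C8 (aldehyde carbon) and C7 (enoate β-carbon) are both electrophilic, and reduction of the C13–Br bond by CrCl2 reverses the polarity of C7. The C14 hydroxyl, 1,4 to C8, lets the β,γ-unsaturated aldehyde be stored as a five-membered lactol.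

Key step: step 17

Assumption: one enantiomer of the ligand is taken to deliver the allyl unit to the Re face of the C8 aldehyde, which gives (7R,8S); a trial settles the choice.

**Step 1**
Reactants: 1 (triphenylphosphoranylidene)succinic anhydride; 2 3-[(tert-butyldimethylsilyl)oxy]propanal
Product: 4 (E)-6-[(tert-butyldimethylsilyl)oxy]-3-(methoxycarbonyl)hex-3-enoic acid, via ylide half ester 3 (not isolated)
Conditions: MeOH (1.1 equiv), CH2Cl2, rt, 1 h; then 2, rt → 40 °C
Reagents that add atoms: methanol, CO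
Why: Methanolysis of the anhydride gives the ester-stabilised ylide 3, whose Wittig reaction with an aliphatic aldehyde should be E-selective (ester trans to the new chain), which places C9 cis to C2 across C10=C1 as the target requires.

**Step 2**
Reactants: 4 (E)-6-[(tert-butyldimethylsilyl)oxy]-3-(methoxycarbonyl)hex-3-enoic acid
Product: 6 (E)-4-{3-[(tert-butyldimethylsilyl)oxy]propylidene}dihydrofuran-2(3H)-one, via hydroxy acid 5 (not isolated)
Conditions: KOH (1.0 equiv), EtOH, 0 °C; CaCl2, NaBH4, EtOH/THF, –10 °C → rt; cold 1 M HCl to pH 3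
Reagents that add atoms: none
Why: Ca(BH4)2 should reduce the conjugated methyl ester but not the carboxylate salt (chemoselective borohydride reduction of an alkylidenesuccinate half ester), and the γ-hydroxy acid lactonises on acidification; no stereocentre is formed and the alkene geometry is untouched.

**Step 3**
Reactants: 6 (E)-4-{3-[(tert-butyldimethylsilyl)oxy]propylidene}dihydrofuran-2(3H)-one
Product: 7 (E)-4-{3-[(tert-butyldimethylsilyl)oxy]propylidene}tetrahydrofuran-2-ol
Conditions: i-Bu2AlH (1.05 equiv), CH2Cl2, –78 °C; aq. potassium sodium tartrate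
Reagents that add atoms: none
Why: Partial reduction of a γ-lactone with one equivalent of i-Bu2AlH at –78 °C should stop at the tetrahedral aluminate and give the lactol on work-up; the anomeric centre is of no consequence.

**Step 4**
Reactants: 7 (E)-4-{3-[(tert-butyldimethylsilyl)oxy]propylidene}tetrahydrofuran-2-ol
Product: 9 (E)-3-(5-methoxydihydrofuran-3(2H)-ylidene)propan-1-ol, via methyl acetal silyl ether 8 (not isolated)
Conditions: CSA (0.1 equiv), MeOH, 0 °C → rt; Et3N quench
Reagents that add atoms: methanol, CO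
Why: Acid-catalysed acetalisation of the lactol in methanol (Fischer-type glycosidation) is fast and the same acid solvolyses the primary TBS ether; the acetal centre forms as a mixture that is removed in step 16.

**Step 5**
Reactants: 9 (E)-3-(5-methoxydihydrofuran-3(2H)-ylidene)propan-1-ol
Product: 10 (E)-4-(3-iodopropylidene)-2-methoxytetrahydrofuran
Conditions: I2, PPh3, imidazole, CH2Cl2, 0 °C
Reagents that add atoms: iodine, II
Why: Appel-type iodination proceeds by SN2 displacement of the alkoxyphosphonium by iodide, and imidazole keeps the medium non-acidic for the acetal.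

**Step 6**
Reactants: 10 (E)-4-(3-iodopropylidene)-2-methoxytetrahydrofuran; 11 methyl 2-[bis(2,2,2-trifluoroethoxy)phosphoryl]acetate
Product: 12 methyl 2-[bis(2,2,2-trifluoroethoxy)phosphoryl]-5-[(E)-5-methoxydihydrofuran-3(2H)-ylidene]pentanoate
Conditions: 11, NaH, DMF, 0 °C; then 10, rt
Reagents that add atoms: none
Why: C-alkylation of the sodium phosphonoacetate by a primary iodide (SN2) should beat elimination because the stabilised carbanion is soft and weakly basic; the new centre α to phosphorus is destroyed in step 7.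

**Step 7**
Reactants: 12 methyl 2-[bis(2,2,2-trifluoroethoxy)phosphoryl]-5-[(E)-5-methoxydihydrofuran-3(2H)-ylidene]pentanoate; 2 3-[(tert-butyldimethylsilyl)oxy]propanal
Product: 13 methyl (2Z)-5-[(tert-butyldimethylsilyl)oxy]-2-{3-[(E)-5-methoxydihydrofuran-3(2H)-ylidene]propyl}pent-2-enoate
Conditions: KN(SiMe3)2, 18-crown-6, THF, –78 °C; then 2, –78 °C
Reagents that add atoms: none
Why: The Still–Gennari olefination of a bis(trifluoroethyl) phosphonate under dissociating conditions should give the kinetic Z-enoate (ester cis to C6), which sets C3 trans to C6 across C4=C5.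

**Step 8**
Reactants: 13 methyl (2Z)-5-[(tert-butyldimethylsilyl)oxy]-2-{3-[(E)-5-methoxydihydrofuran-3(2H)-ylidene]propyl}pent-2-enoate
Product: 14 (2Z)-5-[(tert-butyldimethylsilyl)oxy]-2-{3-[(E)-5-methoxydihydrofuran-3(2H)-ylidene]propyl}pent-2-en-1-ol
Conditions: i-Bu2AlH (2.5 equiv), CH2Cl2, –78 °C; aq. potassium sodium tartrate
Reagents that add atoms: none
Why: 1,2-Reduction of an enoate by i-Bu2AlH gives the allylic alcohol, and the acetal and silyl ether are inert at –78 °C.

**Step 9**
Reactants: 15 methyl (S)-3-hydroxy-2-methylpropanoate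
Product: 16 methyl (S)-3-[(tert-butyldiphenylsilyl)oxy]-2-methylpropanoate
Conditions: TBDPSCl, imidazole, DMF, rt
Reagents that add atoms: tert-butyl(chloro)diphenylsilane, CC(C)(C)[Si](Cl)(c1ccccc1)c1ccccc1
Why: Silylation of the primary alcohol does not touch the stereocentre, and TBDPS is chosen to survive the later acidic steps.

**Step 10**
Reactants: 16 methyl (S)-3-[(tert-butyldiphenylsilyl)oxy]-2-methylpropanoate
Product: 17 (S)-3-[(tert-butyldiphenylsilyl)oxy]-2-methylpropanoic acid
Conditions: LiOH·H2O, THF/MeOH/H2O, 0 °C → rt; 1 M HCl to pH 3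
Reagents that add atoms: lithium hydroxide, [Li+].[OH-]
Why: Saponification with LiOH at low temperature should proceed without epimerisation or β-elimination at the α-centre.

**Step 11**
Reactants: 14 (2Z)-5-[(tert-butyldimethylsilyl)oxy]-2-{3-[(E)-5-methoxydihydrofuran-3(2H)-ylidene]propyl}pent-2-en-1-ol; 17 (S)-3-[(tert-butyldiphenylsilyl)oxy]-2-methylpropanoic acid
Product: 18 (2Z)-5-[(tert-butyldimethylsilyl)oxy]-2-{3-[(E)-5-methoxydihydrofuran-3(2H)-ylidene]propyl}pent-2-en-1-yl (2S)-3-[(tert-butyldiphenylsilyl)oxy]-2-methylpropanoate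
Conditions: EDC·HCl, DMAP (cat.), CH2Cl2, 0 °C → rt
Reagents that add atoms: none
Why: Steglich-type carbodiimide esterification of the primary allylic alcohol carries the (S) centre over unchanged; all hydride steps are finished before the ester is introduced.

**Step 12**
Reactants: 18 the bis-silyl ester from step 11
Product: 19 (2Z)-5-hydroxy-2-{3-[(E)-5-methoxydihydrofuran-3(2H)-ylidene]propyl}pent-2-en-1-yl (2S)-3-[(tert-butyldiphenylsilyl)oxy]-2-methylpropanoate
Conditions: CSA (0.1 equiv), MeOH/CH2Cl2 (1:1), 0 °C; Et3N quench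
Reagents that add atoms: none
Why: Acid-catalysed methanolysis cleaves a primary TBS ether much faster than a primary TBDPS ether, and methanol as solvent keeps the methyl acetal intact.

**Step 13**
Reactants: 19 the C7 alcohol from step 12
Product: 20 (2Z)-2-{3-[(E)-5-methoxydihydrofuran-3(2H)-ylidene]propyl}-5-oxopent-2-en-1-yl (2S)-3-[(tert-butyldiphenylsilyl)oxy]-2-methylpropanoate
Conditions: Dess–Martin periodinane, NaHCO3, CH2Cl2, 0 °C; used crude
Reagents that add atoms: none
Why: Buffered Dess–Martin oxidation should give the β,γ-unsaturated aldehyde without migration of the C4=C5 double bond.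

**Step 14**
Reactants: 20 the aldehyde from step 13; 21 methyl propiolate
Product: 23 methyl (5Z)-3-hydroxy-9-[(E)-5-methoxydihydrofuran-3(2H)-ylidene]-2-methylidene-6-({[(2S)-3-[(tert-butyldiphenylsilyl)oxy]-2-methylpropanoyl]oxy}methyl)non-5-enoate, via vinylalane 22 (not isolated)
Conditions: i-Bu2AlH, N-methylmorpholine N-oxide, 21, THF, 0 °C; then 20, 0 °C → rt; aq. potassium sodium tartrate
Reagents that add atoms: none
Why: Conjugate hydroalumination of the propiolate gives the α-aluminoacrylate 22, which adds 1,2 to aldehydes under non-basic conditions to give the Morita–Baylis–Hillman-type adduct (vinylalumination); the C7 carbinol forms as a mixture that becomes sp2 in step 15.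

**Step 15**
Reactants: 23 the allylic alcohol from step 14
Product: 24 methyl (2Z,5Z)-2-(bromomethyl)-9-[(E)-5-methoxydihydrofuran-3(2H)-ylidene]-6-({[(2S)-3-[(tert-butyldiphenylsilyl)oxy]-2-methylpropanoyl]oxy}methyl)nona-2,5-dienoate
Conditions: NBS, Me2S, CH2Cl2, 0 °C; then 23, 0 °C → rt
Reagents that add atoms: N-bromosuccinimide, O=C1CCC(=O)N1Br
Why: Bromodimethylsulfonium activates the alcohol and bromide attacks C13 with allylic transposition (SN2′), which should give the favoured (Z)-2-(bromomethyl)enoate.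

**Step 16**
Reactants: 24 the methyl acetal bromide from step 15
Product: 25 methyl (2Z,5Z)-2-(bromomethyl)-9-[(E)-5-hydroxydihydrofuran-3(2H)-ylidene]-6-({[(2S)-3-[(tert-butyldiphenylsilyl)oxy]-2-methylpropanoyl]oxy}methyl)nona-2,5-dienoate
Conditions: AcOH/THF/H2O (3:1:1), 0 °C → rt
Reagents that add atoms: water, O
Why: Mild acid hydrolysis of a 2-alkoxytetrahydrofuran acetal through the cyclic oxocarbenium ion should leave the TBDPS ether, both esters and the allylic bromide untouched.

**Step 17**
Reactants: 25 the lactol bromide from step 16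
Product: 28 [(3aR,5Z,9E,11aS)-10-(hydroxymethyl)-3-methylidene-2-oxo-2,3,3a,4,7,8,11,11a-octahydrocyclodeca[b]furan-6-yl]methyl (2S)-3-[(tert-butyldiphenylsilyl)oxy]-2-methylpropanoate, via allylchromium aldehyde 26 (not isolated), via seco hydroxy ester 27 (not isolated)
Conditions: CrCl2 (4 equiv), chiral 3,6-diphenyl-1,8-bis(4-isopropyl-4,5-dihydrooxazol-2-yl)-9H-carbazole (4.4 equiv, the enantiomer that gives 7R,8S), i-Pr2NEt (4.4 equiv), THF, rt, 1 h; 25 by syringe pump over 12 h (2 mM final), rt; aq. NH4Cl; then PPTS (cat.), CH2Cl2, rt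
Reagents that add atoms: none
Why: Proposed new method: two equivalents of divalent chromium reduce the C13–Br bond to the allylchromium species 26 (trivalent chromium, held by the chiral carbazole bis(oxazoline) ligand), the lactol opens to its hydroxy aldehyde, and C7, the γ-carbon of the 2-(methoxycarbonyl)allyl unit, adds to C8 through a closed six-membered chair transition state (SE2′), after which O8 displaces methoxide from C12. The closest known reaction types are the ligand-free Nozaki–Hiyama macrocyclisation of ω-formyl 2-(bromomethyl)enoates to ten-membered germacranolide lactones and the ligand-controlled intermolecular 2-(alkoxycarbonyl)allylation of aldehydes by chromium; their union in an enantioselective ring closure on a lactol is the new element. The carbocycle closes by 10-exo-trig attack on the C=O with allylic transposition in the nucleophile, and the lactone by 5-exo-trig acyl substitution. The 7,8-anti (trans-lactone) relationship is expected from the chair in which both ring bonds, C7–C6 and C8–C9, are equatorial, the allylchromium equilibrating by 1,3-metal shift to the geometry with C6 anti to CH2Cr; the absolute configuration (7R,8S, Re face of C8) is set by the ligand, since the (S) centre of the side chain is too remote to direct. The step needs γ- over α-attack (closed transition state), ring closure over oligomerisation (slow addition, the Z-alkene as a turn, and slow release of free aldehyde from the lactol) and no migration of C10=C1 into conjugation (the β,γ-unsaturated aldehyde exists only transiently).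

**Step 18**
Reactants: 28 the macrocyclic lactone silyl ether from step 17
Product: 29 [(3aR,5Z,9E,11aS)-10-(hydroxymethyl)-3-methylidene-2-oxo-2,3,3a,4,7,8,11,11a-octahydrocyclodeca[b]furan-6-yl]methyl (2S)-3-hydroxy-2-methylpropanoate (CNP0241696.1)
Conditions: HF·pyridine, pyridine, THF, 0 °C → rt
Reagents that add atoms: none
Why: Fluoride-mediated desilylation under non-basic conditions should free the primary alcohol without conjugate addition to the α-methylene lactone or elimination in the β-hydroxy ester.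

**Compound list**
1 | (triphenylphosphoranylidene)succinic anhydride (also available in one operation from PPh3 and maleic anhydride) | O=C1OC(=O)C(C1)=P(c1ccccc1)(c1ccccc1)c1ccccc1 | starting material
2 | 3-[(tert-butyldimethylsilyl)oxy]propanal | O=CCCO[Si](C)(C)C(C)(C)C | starting material
3 | methyl hydrogen 2-(triphenylphosphoranylidene)succinate (ester on the ylide carbon) | COC(=O)C(CC(=O)O)=P(c1ccccc1)(c1ccccc1)c1ccccc1 | intermediate (not isolated)
4 | (E)-6-[(tert-butyldimethylsilyl)oxy]-3-(methoxycarbonyl)hex-3-enoic acid | OC(=O)C/C(C(=O)OC)=C\CCO[Si](C)(C)C(C)(C)C | intermediate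
5 | (E)-6-[(tert-butyldimethylsilyl)oxy]-3-(hydroxymethyl)hex-3-enoic acid | OC(=O)C/C(CO)=C\CCO[Si](C)(C)C(C)(C)C | intermediate (not isolated)
6 | (E)-4-{3-[(tert-butyldimethylsilyl)oxy]propylidene}dihydrofuran-2(3H)-one | O=C1C/C(CO1)=C\CCO[Si](C)(C)C(C)(C)C | intermediate
7 | (E)-4-{3-[(tert-butyldimethylsilyl)oxy]propylidene}tetrahydrofuran-2-ol (anomers) | OC1C/C(CO1)=C\CCO[Si](C)(C)C(C)(C)C | intermediate
8 | (E)-tert-butyl{[3-(5-methoxydihydrofuran-3(2H)-ylidene)propyl]oxy}dimethylsilane | COC1C/C(CO1)=C\CCO[Si](C)(C)C(C)(C)C | intermediate (not isolated)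
9 | (E)-3-(5-methoxydihydrofuran-3(2H)-ylidene)propan-1-ol | COC1C/C(CO1)=C\CCO | intermediate
10 | (E)-4-(3-iodopropylidene)-2-methoxytetrahydrofuran | COC1C/C(CO1)=C\CCI | intermediate
11 | methyl 2-[bis(2,2,2-trifluoroethoxy)phosphoryl]acetate | COC(=O)CP(=O)(OCC(F)(F)F)OCC(F)(F)F | starting material
12 | methyl 2-[bis(2,2,2-trifluoroethoxy)phosphoryl]-5-[(E)-5-methoxydihydrofuran-3(2H)-ylidene]pentanoate | COC1C/C(CO1)=C\CCC(C(=O)OC)P(=O)(OCC(F)(F)F)OCC(F)(F)F | intermediate
13 | methyl (2Z)-5-[(tert-butyldimethylsilyl)oxy]-2-{3-[(E)-5-methoxydihydrofuran-3(2H)-ylidene]propyl}pent-2-enoate | COC1C/C(CO1)=C\CC/C(C(=O)OC)=C/CCO[Si](C)(C)C(C)(C)C | intermediate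
14 | (2Z)-5-[(tert-butyldimethylsilyl)oxy]-2-{3-[(E)-5-methoxydihydrofuran-3(2H)-ylidene]propyl}pent-2-en-1-ol | COC1C/C(CO1)=C\CC/C(CO)=C/CCO[Si](C)(C)C(C)(C)C | intermediate
15 | methyl (S)-3-hydroxy-2-methylpropanoate | COC(=O)[C@@H](C)CO | starting material
16 | methyl (S)-3-[(tert-butyldiphenylsilyl)oxy]-2-methylpropanoate | COC(=O)[C@@H](C)CO[Si](c1ccccc1)(c1ccccc1)C(C)(C)C | intermediate
17 | (S)-3-[(tert-butyldiphenylsilyl)oxy]-2-methylpropanoic acid | OC(=O)[C@@H](C)CO[Si](c1ccccc1)(c1ccccc1)C(C)(C)C | intermediate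
18 | (2Z)-5-[(tert-butyldimethylsilyl)oxy]-2-{3-[(E)-5-methoxydihydrofuran-3(2H)-ylidene]propyl}pent-2-en-1-yl (2S)-3-[(tert-butyldiphenylsilyl)oxy]-2-methylpropanoate | COC1C/C(CO1)=C\CC/C(COC(=O)[C@@H](C)CO[Si](c2ccccc2)(c2ccccc2)C(C)(C)C)=C/CCO[Si](C)(C)C(C)(C)C | intermediate
19 | (2Z)-5-hydroxy-2-{3-[(E)-5-methoxydihydrofuran-3(2H)-ylidene]propyl}pent-2-en-1-yl (2S)-3-[(tert-butyldiphenylsilyl)oxy]-2-methylpropanoate | COC1C/C(CO1)=C\CC/C(COC(=O)[C@@H](C)CO[Si](c2ccccc2)(c2ccccc2)C(C)(C)C)=C/CCO | intermediate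
20 | (2Z)-2-{3-[(E)-5-methoxydihydrofuran-3(2H)-ylidene]propyl}-5-oxopent-2-en-1-yl (2S)-3-[(tert-butyldiphenylsilyl)oxy]-2-methylpropanoate | COC1C/C(CO1)=C\CC/C(COC(=O)[C@@H](C)CO[Si](c2ccccc2)(c2ccccc2)C(C)(C)C)=C/CC=O | intermediate
21 | methyl propiolate | C#CC(=O)OC | starting material
22 | methyl 2-(diisobutylalumanyl)prop-2-enoate | C=C(C(=O)OC)[Al](CC(C)C)CC(C)C | intermediate (not isolated)
23 | methyl (5Z)-3-hydroxy-9-[(E)-5-methoxydihydrofuran-3(2H)-ylidene]-2-methylidene-6-({[(2S)-3-[(tert-butyldiphenylsilyl)oxy]-2-methylpropanoyl]oxy}methyl)non-5-enoate | COC1C/C(CO1)=C\CC/C(COC(=O)[C@@H](C)CO[Si](c2ccccc2)(c2ccccc2)C(C)(C)C)=C/CC(O)C(=C)C(=O)OC | intermediate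
24 | methyl (2Z,5Z)-2-(bromomethyl)-9-[(E)-5-methoxydihydrofuran-3(2H)-ylidene]-6-({[(2S)-3-[(tert-butyldiphenylsilyl)oxy]-2-methylpropanoyl]oxy}methyl)nona-2,5-dienoate | COC1C/C(CO1)=C\CC/C(COC(=O)[C@@H](C)CO[Si](c2ccccc2)(c2ccccc2)C(C)(C)C)=C/C/C=C(\CBr)C(=O)OC | intermediate
25 | methyl (2Z,5Z)-2-(bromomethyl)-9-[(E)-5-hydroxydihydrofuran-3(2H)-ylidene]-6-({[(2S)-3-[(tert-butyldiphenylsilyl)oxy]-2-methylpropanoyl]oxy}methyl)nona-2,5-dienoate (lactol, anomers) | OC1C/C(CO1)=C\CC/C(COC(=O)[C@@H](C)CO[Si](c2ccccc2)(c2ccccc2)C(C)(C)C)=C/C/C=C(\CBr)C(=O)OC | intermediate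
26 | open-chain hydroxy aldehyde with the allylchromium unit bound at C13 (trivalent chromium; chloride ligands drawn, chiral ligand omitted; C7=C11 geometry mobile) | O=CC/C(CO)=C\CC/C(COC(=O)[C@@H](C)CO[Si](c1ccccc1)(c1ccccc1)C(C)(C)C)=C/CC=C(C[Cr](Cl)Cl)C(=O)OC | intermediate (not isolated)
27 | methyl 2-{(1R,2S,4E,8Z)-2-hydroxy-4-(hydroxymethyl)-8-({[(2S)-3-[(tert-butyldiphenylsilyl)oxy]-2-methylpropanoyl]oxy}methyl)cyclodeca-4,8-dien-1-yl}prop-2-enoate | O[C@H]1C/C(CO)=C\CC/C(COC(=O)[C@@H](C)CO[Si](c2ccccc2)(c2ccccc2)C(C)(C)C)=C/C[C@@H]1C(=C)C(=O)OC | intermediate (not isolated)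
28 | [(3aR,5Z,9E,11aS)-10-(hydroxymethyl)-3-methylidene-2-oxo-2,3,3a,4,7,8,11,11a-octahydrocyclodeca[b]furan-6-yl]methyl (2S)-3-[(tert-butyldiphenylsilyl)oxy]-2-methylpropanoate | C=C1C(=O)O[C@H]2C/C(CO)=C\CC/C(COC(=O)[C@@H](C)CO[Si](c3ccccc3)(c3ccccc3)C(C)(C)C)=C/C[C@H]12 | intermediate
29 | [(3aR,5Z,9E,11aS)-10-(hydroxymethyl)-3-methylidene-2-oxo-2,3,3a,4,7,8,11,11a-octahydrocyclodeca[b]furan-6-yl]methyl (2S)-3-hydroxy-2-methylpropanoate | C=C1C(=O)O[C@H]2C/C(CO)=C\CC/C(COC(=O)[C@@H](C)CO)=C/C[C@H]12 | target

**Step count**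
Total: 18 steps. Longest linear sequence: 16 steps (steps 1–8 and 11–18); steps 9–10 make the side-chain acid.

**Steps most likely to fail**

Step 17 (labelled step). The ligand may give poor facial control, or the ligated chromium may react sluggishly with the lactol, so that the ring forms in both enantiomeric series or slowly. The fallback uses the known ligand-free ring closure and obtains stereochemical purity by separation. It sets out from 25, which is treated with CrCl2 alone in THF/DMF under slow addition. Because 25 already carries the (S) side chain, the two trans-fused products are diastereomers. The unwanted ring series passes through methyl 2-{(1S,2R,4E,8Z)-2-hydroxy-4-(hydroxymethyl)-8-(acyloxymethyl)cyclodeca-4,8-dien-1-yl}prop-2-enoate F1 and lactonises to the (3aS,11aR) lactone F2. F2 is removed from 28 by preparative HPLC, and the fallback comes back to the route at 28.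

Step 14. The β,γ-unsaturated aldehyde may isomerise to the conjugated enal, or react incompletely, under the Lewis-acidic aluminium reagent. The fallback is a low-temperature aldol route to the same adduct. It sets out from 20, which is added at –78 °C to the lithium enolate of methyl 3-(dimethylamino)propanoate (LDA, THF) to give the β-hydroxy α-(dimethylaminomethyl) ester F3. Methylation with MeI gives the trimethylammonium iodide F4, and elimination with K2CO3 in acetone gives the α-methylene β-hydroxy ester. The fallback comes back to the route at 23.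

Step 7. Z selectivity may erode with the α-branched phosphonate, and elimination may compete in the alkylation that makes it (step 6). The fallback builds C4=C5 by the known Z-selective Wittig reaction of an α-alkoxy ketone with an unstabilised ylide. It sets out from 10: iodine–lithium exchange (t-BuLi, Et2O, –78 °C) gives the alkyllithium F5, which is acylated with N-methoxy-2-[(4-methoxybenzyl)oxy]-N-methylacetamide to 1-[(4-methoxybenzyl)oxy]-5-[(E)-5-methoxydihydrofuran-3(2H)-ylidene]pentan-2-one F6. Wittig reaction with the ylide from {3-[(tert-butyldimethylsilyl)oxy]propyl}triphenylphosphonium bromide and NaN(SiMe3)2 (THF, –78 °C) should give the Z-trisubstituted allylic PMB ether F7. DDQ in CH2Cl2/pH 7 buffer removes the PMB group, and the fallback comes back to the route at 14.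

**Further compounds**
F1 | step 17 | methyl 2-{(1S,2R,4E,8Z)-2-hydroxy-4-(hydroxymethyl)-8-({[(2S)-3-[(tert-butyldiphenylsilyl)oxy]-2-methylpropanoyl]oxy}methyl)cyclodeca-4,8-dien-1-yl}prop-2-enoate | O[C@@H]1C/C(CO)=C\CC/C(COC(=O)[C@@H](C)CO[Si](c2ccccc2)(c2ccccc2)C(C)(C)C)=C/C[C@H]1C(=C)C(=O)OC
F2 | step 17 | [(3aS,5Z,9E,11aR)-10-(hydroxymethyl)-3-methylidene-2-oxo-2,3,3a,4,7,8,11,11a-octahydrocyclodeca[b]furan-6-yl]methyl (2S)-3-[(tert-butyldiphenylsilyl)oxy]-2-methylpropanoate | C=C1C(=O)O[C@@H]2C/C(CO)=C\CC/C(COC(=O)[C@@H](C)CO[Si](c3ccccc3)(c3ccccc3)C(C)(C)C)=C/C[C@@H]12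
F3 | step 14 | methyl (5Z)-2-[(dimethylamino)methyl]-3-hydroxy-9-[(E)-5-methoxydihydrofuran-3(2H)-ylidene]-6-({[(2S)-3-[(tert-butyldiphenylsilyl)oxy]-2-methylpropanoyl]oxy}methyl)non-5-enoate | COC1C/C(CO1)=C\CC/C(COC(=O)[C@@H](C)CO[Si](c2ccccc2)(c2ccccc2)C(C)(C)C)=C/CC(O)C(CN(C)C)C(=O)OC
F4 | step 14 | trimethylammonium iodide of F3 | COC1C/C(CO1)=C\CC/C(COC(=O)[C@@H](C)CO[Si](c2ccccc2)(c2ccccc2)C(C)(C)C)=C/CC(O)C(C[N+](C)(C)C)C(=O)OC.[I-]
F5 | step 7 | (E)-[3-(5-methoxydihydrofuran-3(2H)-ylidene)propyl]lithium | COC1C/C(CO1)=C\CC[Li]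
F6 | step 7 | 1-[(4-methoxybenzyl)oxy]-5-[(E)-5-methoxydihydrofuran-3(2H)-ylidene]pentan-2-one | COC1C/C(CO1)=C\CCC(=O)COCc2ccc(OC)cc2
F7 | step 7 | tert-butyl{[(3Z)-4-{[(4-methoxybenzyl)oxy]methyl}-7-[(E)-5-methoxydihydrofuran-3(2H)-ylidene]hept-3-en-1-yl]oxy}dimethylsilane | COC1C/C(CO1)=C\CC/C(COCc2ccc(OC)cc2)=C/CCO[Si](C)(C)C(C)(C)C
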